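**Retrosynthetic overview**

1. The amide C–N bond is cut to give an amino-diol head group and (4E,7R,9S)-7-methoxy-9-methylhexadec-4-enoic acid; the acid goes back through a Johnson–Claisen rearrangement (4E alkene) and a Brown allylation (C7) to (S)-citronellol (C9).
2. The strategy rests on the three-carbon array C1'–C2'–C3' on C2 of the cyclohexenone, CH2OMe–CH(NH)–CH(OH). It is an anti 2-amino-1,3-diol, so it is traced to a trans (2S,3S)-2,3-epoxy alcohol whose C2' is opened with inversion by a carbamate nitrogen tethered to O1'.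
3. The epoxy alcohol comes from titanium–tartrate epoxidation of a 2-[(E)-3-hydroxyprop-1-enyl]cyclohexenone, itself from Stille coupling of the 2-iodoenone with an (E)-stannyl allyl alcohol.
4. The iodoenone comes from the cyclohexenone (ring A), closed by ring-closing metathesis of a dienone whose C4/C5 centres are set by a (Z)-crotylboration of methyl 2,2-dimethyl-3-oxopropanoate.
5. Ring order: ring A first, the oxirane second (key step), a temporary oxazolidinone third; both heterocycles are opened again before the amide coupling.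

Key step: step 12

Remark: the carbinol carbons made by the two vinyl Grignard additions later become sp2 and are carried as epimer mixtures; each diisopinocampheylborane is specified by the α-pinene enantiomer it derives from and the aldehyde face it attacks. TBSO = tert-butyldimethylsilyloxy.

**Ring A and the dienol**

Step 1
Reactants: 1 methyl 3-hydroxy-2,2-dimethylpropanoate
Product: 2 methyl 2,2-dimethyl-3-oxopropanoate
Conditions: TEMPO (cat.), PhI(OAc)2, CH2Cl2, rt
Reagents that add atoms: none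
Why: TEMPO/PhI(OAc)2 (oxoammonium) oxidation takes the primary alcohol to the aldehyde without over-oxidation, and the quaternary α-carbon excludes enolisation or aldol self-condensation.

Step 2
Reactants: 2 methyl 2,2-dimethyl-3-oxopropanoate; 3 cis-but-2-ene
Product: 5 methyl (3R,4S)-3-hydroxy-2,2,4-trimethylhex-5-enoate, via (Z)-crotyldiisopinocampheylborane 4 (not isolated)
Conditions: 3, KOtBu, n-BuLi, THF, −78 → −45 °C; (+)-Ipc2BOMe [from (−)-α-pinene], −78 °C; BF3·OEt2; then 2, −78 °C; NaBO3·4H2O, H2O, rt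
Reagents that add atoms: (+)-B-methoxydiisopinocampheylborane, COB([C@H]1C[C@H]2C[C@@H]([C@@H]1C)C2(C)C)[C@H]1C[C@H]2C[C@@H]([C@@H]1C)C2(C)C (boron and isopinocampheyl groups of 4 only; none of its atoms stay in 5)
Why: Brown crotylboration through a closed chair (Zimmerman–Traxler) transition state: the Z crotyl geometry gives the 3,4-syn adduct and the isopinocampheyl groups from (−)-α-pinene deliver the crotyl unit to the Re face of the aldehyde, setting 3R,4S (the later trans C4-methyl/C5-oxygen pair of ring A).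

Step 3
Reactants: 5 methyl (3R,4S)-3-hydroxy-2,2,4-trimethylhex-5-enoate
Product: 6 methyl (3R,4S)-3-TBSO-2,2,4-trimethylhex-5-enoate
Conditions: TBSOTf, 2,6-lutidine, CH2Cl2, 0 °C → rt
Reagents that add atoms: tert-butyldimethylsilyl trifluoromethanesulfonate, CC(C)(C)[Si](C)(C)OS(=O)(=O)C(F)(F)F
Why: Silylation with the silyl triflate and 2,6-lutidine is the standard answer to a hindered secondary alcohol next to a quaternary carbon and leaves both stereocentres untouched.

Step 4
Reactants: 6 methyl (3R,4S)-3-TBSO-2,2,4-trimethylhex-5-enoate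
Product: 7 (3R,4S)-3-TBSO-2,2,4-trimethylhex-5-en-1-ol
Conditions: i-Bu2AlH (2.5 equiv), CH2Cl2, −78 → 0 °C; aq. potassium sodium tartrate
Reagents that add atoms: none
Why: Full hydride reduction of the ester with excess i-Bu2AlH gives the neopentyl alcohol cleanly, avoiding the aldehyde/alcohol mixtures of a partial reduction.

Step 5
Reactants: 7 (3R,4S)-3-TBSO-2,2,4-trimethylhex-5-en-1-ol
Product: 8 (3R,4S)-3-TBSO-2,2,4-trimethylhex-5-enal
Conditions: Dess–Martin periodinane, CH2Cl2, 0 °C → rt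
Reagents that add atoms: none
Why: Dess–Martin oxidation stops at the aldehyde, which cannot epimerise because its α-carbon is quaternary.

Step 6
Reactants: 8 (3R,4S)-3-TBSO-2,2,4-trimethylhex-5-enal
Product: 9 (5R,6S)-5-TBSO-4,4,6-trimethylocta-1,7-dien-3-ol (both C3 epimers)
Conditions: vinylmagnesium bromide, THF, −78 → 0 °C
Reagents that add atoms: vinylmagnesium bromide, C=C[Mg]Br
Why: Grignard 1,2-addition to the aldehyde; the new carbinol forms as an epimer mixture that is removed by oxidation in step 7.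

Step 7
Reactants: 9 (5R,6S)-5-TBSO-4,4,6-trimethylocta-1,7-dien-3-ol
Product: 10 (5R,6S)-5-TBSO-4,4,6-trimethylocta-1,7-dien-3-one
Conditions: Dess–Martin periodinane, CH2Cl2, 0 °C → rt
Reagents that add atoms: none
Why: Dess–Martin oxidation of the secondary allylic alcohol gives the vinyl ketone under neutral conditions that avoid conjugate addition to it.

Step 8
Reactants: 10 (5R,6S)-5-TBSO-4,4,6-trimethylocta-1,7-dien-3-one
Product: 11 (4S,5R)-5-TBSO-4,6,6-trimethylcyclohex-2-en-1-one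
Conditions: second-generation Grubbs catalyst (H2IMes)(PCy3)Cl2Ru=CHPh (3 mol %), CH2Cl2 (5 mM), 40 °C
Reagents that add atoms: none
Why: Ring-closing metathesis of the 1,7-diene forms the six-membered enone (ring A) with loss of ethene, a closure for which the N-heterocyclic-carbene ruthenium alkylidene tolerates the electron-poor vinyl ketone.

Step 9
Reactants: 11 (4S,5R)-5-TBSO-4,6,6-trimethylcyclohex-2-en-1-one
Product: 12 (4S,5R)-5-TBSO-2-iodo-4,6,6-trimethylcyclohex-2-en-1-one
Conditions: I2, pyridine, CH2Cl2, 0 °C → rt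
Reagents that add atoms: iodine, II
Why: α-Iodination of the enone by the iodine/pyridine addition–elimination sequence (conjugate addition of pyridine, iodination of the enolate, loss of pyridine) gives the 2-iodoenone and does not touch C4.

Step 10
Reactants: 13 prop-2-yn-1-ol
Product: 14 (E)-3-(tributylstannyl)prop-2-en-1-ol
Conditions: Bu3SnH, AIBN (cat.), neat, 80 °C; chromatography
Reagents that add atoms: tributyltin hydride, CCCC[SnH](CCCC)CCCC
Why: Radical hydrostannation of the terminal alkyne under thermodynamic control (reversible stannyl radical addition) gives mainly the (E)-β-stannyl alkene, which is separated from the minor α- and Z-isomers.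

Step 11
Reactants: 12 (4S,5R)-5-TBSO-2-iodo-4,6,6-trimethylcyclohex-2-en-1-one; 14 (E)-3-(tributylstannyl)prop-2-en-1-ol
Product: 15 (4S,5R)-5-TBSO-2-[(1E)-3-hydroxyprop-1-en-1-yl]-4,6,6-trimethylcyclohex-2-en-1-one
Conditions: Pd2(dba)3 (2.5 mol %), AsPh3, CuI, NMP, rt → 50 °C
Reagents that add atoms: none
Why: Stille coupling of the α-iodoenone with the alkenylstannane (zerovalent palladium, AsPh3 ligand, CuI co-catalyst) proceeds with retention of the E geometry and tolerates the free hydroxyl and the enone.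

**Key step**

Step 12
Reactants: 15 (4S,5R)-5-TBSO-2-[(1E)-3-hydroxyprop-1-en-1-yl]-4,6,6-trimethylcyclohex-2-en-1-one
Product: 16 (4S,5R)-5-TBSO-2-[(2S,3S)-3-(hydroxymethyl)oxiran-2-yl]-4,6,6-trimethylcyclohex-2-en-1-one
Conditions: Ti(OiPr)4 (10 mol %), L-(+)-diethyl tartrate (12 mol %), t-BuOOH (anhydrous, 2 equiv), 4 Å MS, CH2Cl2, −20 °C
Reagents that add atoms: tert-butyl hydroperoxide, CC(C)(C)OO
Why: Sharpless–Katsuki asymmetric epoxidation: the allylic alcohol and t-BuOOH exchange onto the titanium tartrate dimer and the peroxide oxygen is transferred in a concerted step to one face of the bound C2'=C3' alkene, so the oxirane is closed by a single oxygen-atom transfer that makes both C–O bonds at once (formally a [2+1] addition). The closest known reaction type is the epoxidation of (2E,4E)-dienols at the alkene next to the carbinol, the usual entry to anti 2-amino-1,3-diols of the sphingosine class. The E geometry is carried stereospecifically into the trans oxirane, and the L-(+)-tartrate ligand (oxygen delivered from below when CH2OH is drawn at the lower right) fixes both new centres as 2'S,3'S by reagent control. The step needs chemoselectivity for the side-chain alkene, enantioface control independent of the ring centres, and survival of an allylic oxirane. The ring alkene is an electron-poor enone with no hydroxyl to bind titanium, C4 and C5 are remote from the reacting alkene, and the electron-withdrawing enone disfavours ionisation of the allylic C–O bond, so the catalytic, sieve-dried protocol at −20 °C should deliver 16 intact.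

**Amino alcohol and head group**

Step 13
Reactants: 16 (4S,5R)-5-TBSO-2-[(2S,3S)-3-(hydroxymethyl)oxiran-2-yl]-4,6,6-trimethylcyclohex-2-en-1-one
Product: 18 {(2S,3S)-3-[(3S,4R)-4-TBSO-3,5,5-trimethyl-6-oxocyclohex-1-en-1-yl]oxiran-2-yl}methyl carbamate, via N-trichloroacetyl carbamate 17 (not isolated)
Conditions: Cl3CC(O)NCO, CH2Cl2, 0 °C; then K2CO3, MeOH, 0 °C
Reagents that add atoms: trichloroacetyl isocyanate, O=C=NC(=O)C(Cl)(Cl)Cl
Why: Carbamoylation of the primary alcohol with the highly electrophilic acyl isocyanate followed by mild methanolysis of the trichloroacetyl imide gives the primary carbamate under conditions that neither open the oxirane nor enolise the enone.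

Step 14
Reactants: 18 {(2S,3S)-3-[(3S,4R)-4-TBSO-3,5,5-trimethyl-6-oxocyclohex-1-en-1-yl]oxiran-2-yl}methyl carbamate
Product: 19 (4R)-4-{(S)-hydroxy[(3S,4R)-4-TBSO-3,5,5-trimethyl-6-oxocyclohex-1-en-1-yl]methyl}-1,3-oxazolidin-2-one
Conditions: NaN(SiMe3)2 (1.05 equiv), THF, −40 → 0 °C; AcOH
Reagents that add atoms: none
Why: Intramolecular nitrogen delivery: the carbamate anion opens the oxirane by 5-exo-tet SN2 attack at C2' (the carbon next to CH2O), inverting it to R while C3' keeps its S oxygen, and one equivalent of base in the cold keeps N–H deprotonation ahead of γ-deprotonation of the enone.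

Step 15
Reactants: 19 (4R)-4-{(S)-hydroxy[(3S,4R)-4-TBSO-3,5,5-trimethyl-6-oxocyclohex-1-en-1-yl]methyl}-1,3-oxazolidin-2-one
Product: 20 (4R)-4-{(S)-TBSO[(3S,4R)-4-TBSO-3,5,5-trimethyl-6-oxocyclohex-1-en-1-yl]methyl}-1,3-oxazolidin-2-one
Conditions: TBSOTf, 2,6-lutidine, CH2Cl2, −20 → 0 °C; MeOH/aq. NaHCO3 work-up
Reagents that add atoms: tert-butyldimethylsilyl trifluoromethanesulfonate, CC(C)(C)[Si](C)(C)OS(=O)(=O)C(F)(F)F
Why: Silyl triflate silylation protects the C3' hydroxyl so that only the C1' oxygen is free once the carbamate ring is opened; any N-silyl oxazolidinone is hydrolysed on work-up.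

Step 16
Reactants: 20 (4R)-4-{(S)-TBSO[(3S,4R)-4-TBSO-3,5,5-trimethyl-6-oxocyclohex-1-en-1-yl]methyl}-1,3-oxazolidin-2-one
Product: 21 tert-butyl (4R)-4-{(S)-TBSO[(3S,4R)-4-TBSO-3,5,5-trimethyl-6-oxocyclohex-1-en-1-yl]methyl}-2-oxo-1,3-oxazolidine-3-carboxylate
Conditions: Boc2O, DMAP (cat.), Et3N, THF, rt
Reagents that add atoms: di-tert-butyl dicarbonate, CC(C)(C)OC(=O)OC(=O)OC(C)(C)C
Why: DMAP-catalysed N-acylation with Boc2O turns the oxazolidinone into an imide-type carbamate whose ring carbonyl is activated for mild solvolysis.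

Step 17
Reactants: 21 tert-butyl (4R)-4-{(S)-TBSO[(3S,4R)-4-TBSO-3,5,5-trimethyl-6-oxocyclohex-1-en-1-yl]methyl}-2-oxo-1,3-oxazolidine-3-carboxylate
Product: 23 tert-butyl N-{(1S,2R)-1-TBSO-3-hydroxy-1-[(3S,4R)-4-TBSO-3,5,5-trimethyl-6-oxocyclohex-1-en-1-yl]propan-2-yl}carbamate, via methyl carbonate 22 (not isolated)
Conditions: Cs2CO3 (0.2 equiv), MeOH, 0 °C → rt
Reagents that add atoms: methanol, CO (methoxy group of 22 only; none of its heavy atoms stay in 23)
Why: Methoxide from catalytic Cs2CO3 in methanol attacks the less hindered ring carbonyl of the N-Boc oxazolidinone, the Boc-stabilised nitrogen leaves, and methanolysis of the resulting methyl carbonate frees the C1' hydroxyl without touching a stereocentre.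

Step 18
Reactants: 23 tert-butyl N-{(1S,2R)-1-TBSO-3-hydroxy-1-[(3S,4R)-4-TBSO-3,5,5-trimethyl-6-oxocyclohex-1-en-1-yl]propan-2-yl}carbamate
Product: 24 tert-butyl N-{(1S,2R)-1-TBSO-3-methoxy-1-[(3S,4R)-4-TBSO-3,5,5-trimethyl-6-oxocyclohex-1-en-1-yl]propan-2-yl}carbamate
Conditions: MeI, Ag2O, 4 Å MS, MeCN, rt → 40 °C, dark
Reagents that add atoms: iodomethane, CI
Why: Purdie methylation (MeI, Ag2O) etherifies the primary alcohol under essentially neutral conditions that spare the enone, the silyl ethers and the carbamate N–H.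

Step 19
Reactants: 24 tert-butyl N-{(1S,2R)-1-TBSO-3-methoxy-1-[(3S,4R)-4-TBSO-3,5,5-trimethyl-6-oxocyclohex-1-en-1-yl]propan-2-yl}carbamate
Product: 25 (4S,5R)-2-[(1S,2R)-2-amino-1-hydroxy-3-methoxypropyl]-5-hydroxy-4,6,6-trimethylcyclohex-2-en-1-one hydrochloride
Conditions: HCl (3 M in MeOH), 0 °C → rt
Reagents that add atoms: hydrogen chloride, Cl
Why: Acidolysis in methanol removes the Boc group (loss of isobutene and CO2) and solvolyses both silyl ethers in one operation, leaving the amine as its ammonium salt, protected against condensation with the ring ketone.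

**The C16 acid**

Step 20
Reactants: 26 (S)-citronellol; 27 pent-1-ene
Product: 28 (3S)-3-methyldec-6-en-1-ol (E/Z mixture)
Conditions: second-generation Grubbs catalyst (H2IMes)(PCy3)Cl2Ru=CHPh (3 mol %), 27 (5 equiv), CH2Cl2, 40 °C, sealed vessel
Reagents that add atoms: none
Why: Olefin cross-metathesis of the isopropylidene terminus with excess terminal alkene is driven by loss of isobutene, and the E/Z mixture is irrelevant because the alkene is hydrogenated next.

Step 21
Reactants: 28 (3S)-3-methyldec-6-en-1-ol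
Product: 29 (S)-3-methyldecan-1-ol
Conditions: H2 (1 atm), 10% Pd/C, EtOAc, rt
Reagents that add atoms: none
Why: Heterogeneous catalytic hydrogenation saturates the isolated alkene, and the stereocentre three bonds away is not affected.

Step 22
Reactants: 29 (S)-3-methyldecan-1-ol
Product: 30 (S)-3-methyldecanal
Conditions: TEMPO (cat.), PhI(OAc)2, CH2Cl2, rt
Reagents that add atoms: none
Why: TEMPO/PhI(OAc)2 oxidation gives the aldehyde without over-oxidation, and the β-stereocentre is not epimerisable.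

Step 23
Reactants: 30 (S)-3-methyldecanal
Product: 31 (4S,6S)-6-methyltridec-1-en-4-ol
Conditions: (−)-Ipc2BOMe [from (+)-α-pinene], allylmagnesium bromide, Et2O, 0 °C → rt; then 30, −78 °C; NaBO3·4H2O, H2O, rt
Reagents that add atoms: allylmagnesium bromide, C=CC[Mg]Br
Why: Brown allylboration through a chair transition state: the isopinocampheyl groups from (+)-α-pinene direct the allyl group to the Si face of the aldehyde (the sense that gives (S)-1-phenylbut-3-en-1-ol from benzaldehyde), setting the 4S carbinol by reagent control over the weakly directing β-methyl centre.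

Step 24
Reactants: 31 (4S,6S)-6-methyltridec-1-en-4-ol
Product: 32 (4S,6S)-4-methoxy-6-methyltridec-1-ene
Conditions: NaH, MeI, THF, 0 °C → rt
Reagents that add atoms: iodomethane, CI
Why: Williamson etherification of the sodium alkoxide with MeI installs the 7-methoxy group of the acid with retention at the carbinol carbon.

Step 25
Reactants: 32 (4S,6S)-4-methoxy-6-methyltridec-1-ene
Product: 34 (3R,5S)-3-methoxy-5-methyldodecanal, via secondary ozonide 33 (not isolated)
Conditions: O3, CH2Cl2, −78 °C; then Me2S, −78 °C → rt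
Reagents that add atoms: ozone, [O-][O+]=O
Why: Ozonolysis with reductive work-up cleaves the terminal alkene to the β-methoxy aldehyde, which is used crude to avoid elimination of methanol.

Step 26
Reactants: 34 (3R,5S)-3-methoxy-5-methyldodecanal
Product: 35 (5R,7S)-5-methoxy-7-methyltetradec-1-en-3-ol (both C3 epimers)
Conditions: vinylmagnesium bromide, THF, −78 → 0 °C
Reagents that add atoms: vinylmagnesium bromide, C=C[Mg]Br
Why: Grignard 1,2-addition gives the allylic alcohol as a carbinol epimer mixture, which does not matter because this carbon becomes an alkene carbon in step 27.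

Step 27
Reactants: 35 (5R,7S)-5-methoxy-7-methyltetradec-1-en-3-ol
Product: 38 ethyl (4E,7R,9S)-7-methoxy-9-methylhexadec-4-enoate, via mixed orthoester 36 (not isolated), via ketene acetal 37 (not isolated)
Conditions: MeC(OEt)3 (excess), EtCO2H (cat.), 140 °C, EtOH distilled off
Reagents that add atoms: triethyl orthoacetate, CC(OCC)(OCC)OCC
Why: Johnson–Claisen rearrangement: orthoester exchange and loss of ethanol give the ketene acetal, whose chair [3,3] transition state places the carbinol substituent equatorial and so delivers the 4E γ,δ-unsaturated ester.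

Step 28
Reactants: 38 ethyl (4E,7R,9S)-7-methoxy-9-methylhexadec-4-enoate
Product: 39 (4E,7R,9S)-7-methoxy-9-methylhexadec-4-enoic acid
Conditions: LiOH, THF/MeOH/H2O, rt; then aq. HCl to pH 3
Reagents that add atoms: lithium hydroxide, [Li+].[OH-]
Why: Saponification of the ethyl ester followed by acidification gives the free acid without moving the isolated E alkene.

**Union**

Step 29
Reactants: 25 (4S,5R)-2-[(1S,2R)-2-amino-1-hydroxy-3-methoxypropyl]-5-hydroxy-4,6,6-trimethylcyclohex-2-en-1-one hydrochloride; 39 (4E,7R,9S)-7-methoxy-9-methylhexadec-4-enoic acid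
Product: 41 (4E,7R,9S)-N-{(1S,2R)-1-hydroxy-1-[(3S,4R)-4-hydroxy-3,5,5-trimethyl-6-oxocyclohex-1-en-1-yl]-3-methoxypropan-2-yl}-7-methoxy-9-methylhexadec-4-enamide, via benzotriazolyl ester 40 (not isolated)
Conditions: 39, EDC·HCl, HOBt, CH2Cl2/DMF, 0 °C; then 25, i-Pr2NEt, 0 °C → rt
Reagents that add atoms: 1-hydroxybenzotriazole, On1nnc2ccccc12 (benzotriazolyloxy group of 40 only; none of its atoms stay in 41)
Why: Carbodiimide/HOBt amide coupling acylates the amine liberated in situ far faster than either secondary hydroxyl, closing the route with the N-acyl bond of 41.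

**Compound list**

1 | methyl 3-hydroxy-2,2-dimethylpropanoate | COC(=O)C(C)(C)CO | starting material
2 | methyl 2,2-dimethyl-3-oxopropanoate | COC(=O)C(C)(C)C=O | intermediate
3 | cis-but-2-ene | C/C=C\C | starting material
4 | (Z)-but-2-enyl-diisopinocampheylborane, isopinocampheyl groups from (−)-α-pinene | C/C=C\CB([C@H]1C[C@H]2C[C@@H]([C@@H]1C)C2(C)C)[C@H]1C[C@H]2C[C@@H]([C@@H]1C)C2(C)C | intermediate
5 | methyl (3R,4S)-3-hydroxy-2,2,4-trimethylhex-5-enoate | C=C[C@H](C)[C@@H](O)C(C)(C)C(=O)OC | intermediate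
6 | methyl (3R,4S)-3-[(tert-butyldimethylsilyl)oxy]-2,2,4-trimethylhex-5-enoate | C=C[C@H](C)[C@@H](O[Si](C)(C)C(C)(C)C)C(C)(C)C(=O)OC | intermediate
7 | (3R,4S)-3-[(tert-butyldimethylsilyl)oxy]-2,2,4-trimethylhex-5-en-1-ol | C=C[C@H](C)[C@@H](O[Si](C)(C)C(C)(C)C)C(C)(C)CO | intermediate
8 | (3R,4S)-3-[(tert-butyldimethylsilyl)oxy]-2,2,4-trimethylhex-5-enal | C=C[C@H](C)[C@@H](O[Si](C)(C)C(C)(C)C)C(C)(C)C=O | intermediate
9 | (5R,6S)-5-[(tert-butyldimethylsilyl)oxy]-4,4,6-trimethylocta-1,7-dien-3-ol, both C3 epimers | C=C[C@H](C)[C@@H](O[Si](C)(C)C(C)(C)C)C(C)(C)C(O)C=C | intermediate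
10 | (5R,6S)-5-[(tert-butyldimethylsilyl)oxy]-4,4,6-trimethylocta-1,7-dien-3-one | C=C[C@H](C)[C@@H](O[Si](C)(C)C(C)(C)C)C(C)(C)C(=O)C=C | intermediate
11 | (4S,5R)-5-[(tert-butyldimethylsilyl)oxy]-4,6,6-trimethylcyclohex-2-en-1-one | O=C1C=C[C@H](C)[C@@H](O[Si](C)(C)C(C)(C)C)C1(C)C | intermediate
12 | (4S,5R)-5-[(tert-butyldimethylsilyl)oxy]-2-iodo-4,6,6-trimethylcyclohex-2-en-1-one | O=C1C(I)=C[C@H](C)[C@@H](O[Si](C)(C)C(C)(C)C)C1(C)C | intermediate
13 | prop-2-yn-1-ol | C#CCO | starting material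
14 | (E)-3-(tributylstannyl)prop-2-en-1-ol | CCCC[Sn](CCCC)(CCCC)/C=C/CO | intermediate
15 | (4S,5R)-5-[(tert-butyldimethylsilyl)oxy]-2-[(1E)-3-hydroxyprop-1-en-1-yl]-4,6,6-trimethylcyclohex-2-en-1-one | OC/C=C/C1=C[C@H](C)[C@@H](O[Si](C)(C)C(C)(C)C)C(C)(C)C1=O | intermediate
16 | (4S,5R)-5-[(tert-butyldimethylsilyl)oxy]-2-[(2S,3S)-3-(hydroxymethyl)oxiran-2-yl]-4,6,6-trimethylcyclohex-2-en-1-one | OC[C@@H]1O[C@H]1C2=C[C@H](C)[C@@H](O[Si](C)(C)C(C)(C)C)C(C)(C)C2=O | intermediate
17 | {(2S,3S)-3-[(3S,4R)-4-TBSO-3,5,5-trimethyl-6-oxocyclohex-1-en-1-yl]oxiran-2-yl}methyl N-(trichloroacetyl)carbamate | O=C(NC(=O)C(Cl)(Cl)Cl)OC[C@@H]1O[C@H]1C2=C[C@H](C)[C@@H](O[Si](C)(C)C(C)(C)C)C(C)(C)C2=O | intermediate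
18 | {(2S,3S)-3-[(3S,4R)-4-TBSO-3,5,5-trimethyl-6-oxocyclohex-1-en-1-yl]oxiran-2-yl}methyl carbamate | NC(=O)OC[C@@H]1O[C@H]1C2=C[C@H](C)[C@@H](O[Si](C)(C)C(C)(C)C)C(C)(C)C2=O | intermediate
19 | (4R)-4-{(S)-hydroxy[(3S,4R)-4-TBSO-3,5,5-trimethyl-6-oxocyclohex-1-en-1-yl]methyl}-1,3-oxazolidin-2-one | O=C1OC[C@@H](N1)[C@@H](O)C2=C[C@H](C)[C@@H](O[Si](C)(C)C(C)(C)C)C(C)(C)C2=O | intermediate
20 | (4R)-4-{(S)-TBSO[(3S,4R)-4-TBSO-3,5,5-trimethyl-6-oxocyclohex-1-en-1-yl]methyl}-1,3-oxazolidin-2-one | O=C1OC[C@@H](N1)[C@@H](O[Si](C)(C)C(C)(C)C)C2=C[C@H](C)[C@@H](O[Si](C)(C)C(C)(C)C)C(C)(C)C2=O | intermediate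
21 | tert-butyl (4R)-4-{(S)-TBSO[(3S,4R)-4-TBSO-3,5,5-trimethyl-6-oxocyclohex-1-en-1-yl]methyl}-2-oxo-1,3-oxazolidine-3-carboxylate | O=C1OC[C@@H](N1C(=O)OC(C)(C)C)[C@@H](O[Si](C)(C)C(C)(C)C)C2=C[C@H](C)[C@@H](O[Si](C)(C)C(C)(C)C)C(C)(C)C2=O | intermediate
22 | (2R,3S)-2-[(tert-butoxycarbonyl)amino]-3-TBSO-3-[(3S,4R)-4-TBSO-3,5,5-trimethyl-6-oxocyclohex-1-en-1-yl]propyl methyl carbonate | COC(=O)OC[C@@H](NC(=O)OC(C)(C)C)[C@@H](O[Si](C)(C)C(C)(C)C)C1=C[C@H](C)[C@@H](O[Si](C)(C)C(C)(C)C)C(C)(C)C1=O | intermediate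
23 | tert-butyl N-{(1S,2R)-1-TBSO-3-hydroxy-1-[(3S,4R)-4-TBSO-3,5,5-trimethyl-6-oxocyclohex-1-en-1-yl]propan-2-yl}carbamate | OC[C@@H](NC(=O)OC(C)(C)C)[C@@H](O[Si](C)(C)C(C)(C)C)C1=C[C@H](C)[C@@H](O[Si](C)(C)C(C)(C)C)C(C)(C)C1=O | intermediate
24 | tert-butyl N-{(1S,2R)-1-TBSO-3-methoxy-1-[(3S,4R)-4-TBSO-3,5,5-trimethyl-6-oxocyclohex-1-en-1-yl]propan-2-yl}carbamate | COC[C@@H](NC(=O)OC(C)(C)C)[C@@H](O[Si](C)(C)C(C)(C)C)C1=C[C@H](C)[C@@H](O[Si](C)(C)C(C)(C)C)C(C)(C)C1=O | intermediate
25 | (4S,5R)-2-[(1S,2R)-2-amino-1-hydroxy-3-methoxypropyl]-5-hydroxy-4,6,6-trimethylcyclohex-2-en-1-one hydrochloride | Cl.COC[C@@H](N)[C@@H](O)C1=C[C@H](C)[C@@H](O)C(C)(C)C1=O | intermediate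
26 | (S)-citronellol | CC(C)=CCC[C@H](C)CCO | starting material
27 | pent-1-ene | C=CCCC | starting material
28 | (3S)-3-methyldec-6-en-1-ol, E/Z mixture | CCCC=CCC[C@H](C)CCO | intermediate
29 | (S)-3-methyldecan-1-ol | CCCCCCC[C@H](C)CCO | intermediate
30 | (S)-3-methyldecanal | CCCCCCC[C@H](C)CC=O | intermediate
31 | (4S,6S)-6-methyltridec-1-en-4-ol | CCCCCCC[C@H](C)C[C@H](CC=C)O | intermediate
32 | (4S,6S)-4-methoxy-6-methyltridec-1-ene | CCCCCCC[C@H](C)C[C@H](CC=C)OC | intermediate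
33 | 3-[(2R,4S)-2-methoxy-4-methylundecyl]-1,2,4-trioxolane, both ring epimers | CCCCCCC[C@H](C)C[C@H](CC1OCOO1)OC | intermediate
34 | (3R,5S)-3-methoxy-5-methyldodecanal | CCCCCCC[C@H](C)C[C@H](CC=O)OC | intermediate
35 | (5R,7S)-5-methoxy-7-methyltetradec-1-en-3-ol, both C3 epimers | CCCCCCC[C@H](C)C[C@H](CC(O)C=C)OC | intermediate
36 | (5R,7S)-3-(1,1-diethoxyethoxy)-5-methoxy-7-methyltetradec-1-ene | CCCCCCC[C@H](C)C[C@H](CC(OC(C)(OCC)OCC)C=C)OC | intermediate
37 | (5R,7S)-3-[(1-ethoxyethenyl)oxy]-5-methoxy-7-methyltetradec-1-ene | CCCCCCC[C@H](C)C[C@H](CC(OC(=C)OCC)C=C)OC | intermediate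
38 | ethyl (4E,7R,9S)-7-methoxy-9-methylhexadec-4-enoate | CCCCCCC[C@H](C)C[C@H](C/C=C/CCC(=O)OCC)OC | intermediate
39 | (4E,7R,9S)-7-methoxy-9-methylhexadec-4-enoic acid | CCCCCCC[C@H](C)C[C@H](C/C=C/CCC(=O)O)OC | intermediate
40 | 1H-benzotriazol-1-yl (4E,7R,9S)-7-methoxy-9-methylhexadec-4-enoate | CCCCCCC[C@H](C)C[C@H](C/C=C/CCC(=O)On1nnc2ccccc12)OC | intermediate
41 | (4E,7R,9S)-N-{(1S,2R)-1-hydroxy-1-[(3S,4R)-4-hydroxy-3,5,5-trimethyl-6-oxocyclohex-1-en-1-yl]-3-methoxypropan-2-yl}-7-methoxy-9-methylhexadec-4-enamide (CNP0168625.1) | CCCCCCC[C@H](C)C[C@H](C/C=C/CCC(=O)N[C@H](COC)[C@@H](O)C1=C[C@H](C)[C@@H](O)C(C)(C)C1=O)OC | target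

**Step count and risks**

Total steps: 29 (18 in the head-group line, 1 for the stannane, 9 for the acid, 1 coupling).
Longest linear sequence: 19 steps (steps 1–9, 11–19 and 29).

Steps most likely to fail:

Step 12. What may go wrong: the cross-conjugated dienol may epoxidise slowly, so that enantioface control is incomplete, and the allylic oxirane may be opened by titanium-bound isopropoxide or tartrate. The fallback sets out from iodoenone 12 and drops the epoxide altogether. A Nozaki–Hiyama–Kishi coupling (CrCl2, NiCl2 cat., DMF) with commercial tert-butyl (4R)-4-formyl-2,2-dimethyl-1,3-oxazolidine-3-carboxylate should give, by Felkin–Anh (anti) addition, tert-butyl (4R)-4-{(S)-hydroxy[(3S,4R)-4-TBSO-3,5,5-trimethyl-6-oxocyclohex-1-en-1-yl]methyl}-2,2-dimethyl-1,3-oxazolidine-3-carboxylate F1. Silylation (TBSOTf, 2,6-lutidine) would give its silyl ether, tert-butyl (4R)-4-{(S)-TBSO[(3S,4R)-4-TBSO-3,5,5-trimethyl-6-oxocyclohex-1-en-1-yl]methyl}-2,2-dimethyl-1,3-oxazolidine-3-carboxylate F2. Chemoselective hydrolysis of the N,O-acetonide (BiBr3, MeCN/H2O) then comes back to the route at 23.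

Step 14. What may go wrong: deprotonation at the γ-position (C4–H) may compete with N–H deprotonation, causing epimerisation or vinylogous β-elimination of the oxirane, and the carbamate may migrate to the C3' oxygen. The fallback sets out from 16 and delivers nitrogen under acid instead of base. Cl3CCN with catalytic DBU would give {(2S,3S)-3-[(3S,4R)-4-TBSO-3,5,5-trimethyl-6-oxocyclohex-1-en-1-yl]oxiran-2-yl}methyl 2,2,2-trichloroacetimidate F3. Et2AlCl in CH2Cl2 at −20 °C should promote 5-exo opening at C2' to (4S,5R)-5-TBSO-2-{(S)-hydroxy[(4R)-2-(trichloromethyl)-4,5-dihydro-1,3-oxazol-4-yl]methyl}-4,6,6-trimethylcyclohex-2-en-1-one F4. Silylation would give the corresponding C3' silyl ether, (4S,5R)-5-TBSO-2-{(S)-TBSO[(4R)-2-(trichloromethyl)-4,5-dihydro-1,3-oxazol-4-yl]methyl}-4,6,6-trimethylcyclohex-2-en-1-one F5. Hydrolysis with dilute aqueous HCl in THF would give (4S,5R)-2-[(1S,2R)-2-amino-1-TBSO-3-hydroxypropyl]-5-TBSO-4,6,6-trimethylcyclohex-2-en-1-one hydrochloride F6, and Boc2O/NaHCO3 comes back to the route at 23.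

Step 19. What may go wrong: cleavage of the hindered ring silyl ether may be incomplete, or acid may promote allylic substitution at C3' in methanol. The fallback sets out from 24 and reverses the order of deprotection and acylation. Selective Boc removal (TMSOTf, 2,6-lutidine; then MeOH) would give (4S,5R)-2-[(1S,2R)-2-amino-1-TBSO-3-methoxypropyl]-5-TBSO-4,6,6-trimethylcyclohex-2-en-1-one F7. EDC·HCl/HOBt coupling with 39 would give (4E,7R,9S)-N-{(1S,2R)-1-TBSO-1-[(3S,4R)-4-TBSO-3,5,5-trimethyl-6-oxocyclohex-1-en-1-yl]-3-methoxypropan-2-yl}-7-methoxy-9-methylhexadec-4-enamide F8. Buffered HF·pyridine in THF then comes back to the route at the target 41.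

Further compounds

F1 | step 12 | tert-butyl (4R)-4-{(S)-hydroxy[(3S,4R)-4-TBSO-3,5,5-trimethyl-6-oxocyclohex-1-en-1-yl]methyl}-2,2-dimethyl-1,3-oxazolidine-3-carboxylate | CC1(C)OC[C@@H](N1C(=O)OC(C)(C)C)[C@@H](O)C2=C[C@H](C)[C@@H](O[Si](C)(C)C(C)(C)C)C(C)(C)C2=O
F2 | step 12 | tert-butyl (4R)-4-{(S)-TBSO[(3S,4R)-4-TBSO-3,5,5-trimethyl-6-oxocyclohex-1-en-1-yl]methyl}-2,2-dimethyl-1,3-oxazolidine-3-carboxylate | CC1(C)OC[C@@H](N1C(=O)OC(C)(C)C)[C@@H](O[Si](C)(C)C(C)(C)C)C2=C[C@H](C)[C@@H](O[Si](C)(C)C(C)(C)C)C(C)(C)C2=O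
F3 | step 14 | {(2S,3S)-3-[(3S,4R)-4-TBSO-3,5,5-trimethyl-6-oxocyclohex-1-en-1-yl]oxiran-2-yl}methyl 2,2,2-trichloroacetimidate | N=C(OC[C@@H]1O[C@H]1C2=C[C@H](C)[C@@H](O[Si](C)(C)C(C)(C)C)C(C)(C)C2=O)C(Cl)(Cl)Cl
F4 | step 14 | (4S,5R)-5-TBSO-2-{(S)-hydroxy[(4R)-2-(trichloromethyl)-4,5-dihydro-1,3-oxazol-4-yl]methyl}-4,6,6-trimethylcyclohex-2-en-1-one | ClC(Cl)(Cl)C1=N[C@H](CO1)[C@@H](O)C2=C[C@H](C)[C@@H](O[Si](C)(C)C(C)(C)C)C(C)(C)C2=O
F5 | step 14 | (4S,5R)-5-TBSO-2-{(S)-TBSO[(4R)-2-(trichloromethyl)-4,5-dihydro-1,3-oxazol-4-yl]methyl}-4,6,6-trimethylcyclohex-2-en-1-one | ClC(Cl)(Cl)C1=N[C@H](CO1)[C@@H](O[Si](C)(C)C(C)(C)C)C2=C[C@H](C)[C@@H](O[Si](C)(C)C(C)(C)C)C(C)(C)C2=O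
F6 | step 14 | (4S,5R)-2-[(1S,2R)-2-amino-1-TBSO-3-hydroxypropyl]-5-TBSO-4,6,6-trimethylcyclohex-2-en-1-one hydrochloride | Cl.N[C@H](CO)[C@@H](O[Si](C)(C)C(C)(C)C)C1=C[C@H](C)[C@@H](O[Si](C)(C)C(C)(C)C)C(C)(C)C1=O
F7 | step 19 | (4S,5R)-2-[(1S,2R)-2-amino-1-TBSO-3-methoxypropyl]-5-TBSO-4,6,6-trimethylcyclohex-2-en-1-one | COC[C@@H](N)[C@@H](O[Si](C)(C)C(C)(C)C)C1=C[C@H](C)[C@@H](O[Si](C)(C)C(C)(C)C)C(C)(C)C1=O
F8 | step 19 | (4E,7R,9S)-N-{(1S,2R)-1-TBSO-1-[(3S,4R)-4-TBSO-3,5,5-trimethyl-6-oxocyclohex-1-en-1-yl]-3-methoxypropan-2-yl}-7-methoxy-9-methylhexadec-4-enamide | CCCCCCC[C@H](C)C[C@H](C/C=C/CCC(=O)N[C@H](COC)[C@@H](O[Si](C)(C)C(C)(C)C)C1=C[C@H](C)[C@@H](O[Si](C)(C)C(C)(C)C)C(C)(C)C1=O)OC
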